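## The problem

The target **28** is a biflavonoid. A (2R)-5,7,4'-trihydroxyflavanone and a 5,7,3',4'-tetrahydroxyflavone are joined by a single carbon–carbon bond from C6 of the flavanone ring A to C6' of the catechol ring B of the flavone. This bond is a tri-ortho-substituted biaryl axis, flanked by the oxygenated carbons C5 and C7 on one side and by the flavone-bearing C1' on the other. It must also sit at C6 and not at C8 of a phloroglucinol ring whose three oxygens differ only in which one becomes the pyranone oxygen O1. The only stereocentre is C2 of the flavanone; nothing in the molecule can relay chirality to it, so it must come from a reagent or catalyst. It is fragile: in base or hot acid a flavanone opens to the 2'-hydroxychalcone by retro-oxa-Michael reaction, which racemises C2 and, once O5 is free, lets the ring reclose on the other oxygen (Wessely–Moser exchange of the 6- and 8-linked isomers). The seven free phenols, two of them a catechol, exclude oxidants, strong base and strong Lewis acids at the end, so C2 should be set late and the unmasking should be neutral and spare the flavone C2=C3 bond and the flavanone carbonyl. The feature that opens the route is ring B of the flavone: its two carbon substituents are on adjacent carbons, C1' (to flavone C2) and C6' (to flavanone C6), and its oxygens at C3' and C4' are mirror-related across the C1'–C6' edge. That is the pattern left when a symmetric 4,5-dioxygenated benzyne takes up a carbon nucleophile at one end and a carbon electrophile at the other. Ring A of the flavanone matches it: C6 lies between two oxygenated carbons and para to the future O1, so a 2,6-dialkoxy-4-oxyaryl metal is a symmetric nucleophile and the choice of O1 reduces to giving the para oxygen its own protecting group.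

## Retrosynthesis

**28 from 27.** Seven O–benzyl bonds are cut. Benzyl is the one permanent protecting group because hydrogenolysis is neutral. Acid-labile groups would not survive the flavone closure, and methyl ethers would need Lewis acids that open the flavanone. The forward step must leave the C2=C3 bond, both carbonyls and the benzylic C2–O1 bond alone.

**27 from 25 and 26.** The bond from flavanone C2 to its aryl group is cut, which removes the stereocentre and the 4-oxyphenyl ring. The neighbouring cut, C2–O1 by oxa-Michael closure of a 2'-hydroxychalcone, is reversible and gives weaker catalyst control. Conjugate addition of boronic acid **26** to chromone **25** is irreversible and sets C2 by the ligand. The forward reaction needs face selection, a base-free medium, and preference for the chromone (C2–H) over the flavone in the same molecule (C2 fully substituted).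

**25 from 23.** O1–C2 and C2–C3 of the chromone are cut; C2 is a one-carbon unit at the formate oxidation level, added through enaminone **24**. This leaves the 2-hydroxyacetophenone **23**, the simplest precursor that already fixes which oxygen is O1.

**23 from 21 and 20.** The aryl–acetyl bond is cut. Friedel–Crafts or Fries acetylation would expose six benzyl ethers and a flavone to Lewis acid. Instead, phenol **20** is iodinated to **21** and the acetyl group is brought in by palladium-catalysed coupling of an acetyl anion equivalent, through enol ether **22**. The two positions ortho to the phenol of **20** are equivalent and the para position is the biaryl carbon, so no regiochemical question arises.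

**20 from 18, and 18 from 15 and 17.** The flavone O1–C2 and C2–C3 bonds are cut (Baker–Venkataraman rearrangement through diketone **19**), then the ester C–O bond. This splits the molecule into the biaryl acid **15** and acetophenone **17**, one benzylation away from commercial **16**. The forward sequence needs an acyl transfer at a crowded benzoate and an acid closure that also frees the para oxygen of ring A; that oxygen is therefore carried as a methoxymethyl ether.

**15 from 7, 10 and 11.** Two bonds on adjacent carbons of ring B are cut: C6–C6' and C1'–CO2H. The alternative, a cross-coupling of a 2,6-dialkoxyarylboron reagent with a 2-halobenzoate, has to force a tri-ortho-substituted reductive elimination and uses a boronic acid class that protodeboronates easily. The aryne route forms the axis by addition to a strained triple bond and delivers the carboxyl carbon in the same flask. Grignard reagent **7** adds to aryne **13**, released from dibromide **10** through **12**, and the resulting **14** is trapped with CO2 (**11**). Both partners are symmetric, so only chemoselectivity is asked of the step.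

**7 from 6, 5, 4, 2 and 1.** The C–Mg bond, two O–benzyl bonds, the O–methoxymethyl bond and the C5–O bond are cut in turn, back to 2-bromoresorcinol **1**. The para oxygen is introduced by iridium-catalysed C–H borylation and oxidation (through **3**), because electrophilic substitution does not place a substituent reliably between the two ether oxygens. The borylation is run on the bis-silyl ether **2**, not on a dibenzyl ether: each benzyl group has three unhindered C–H bonds of a monosubstituted benzene, which would compete with the single C5–H. After the new phenol of **4** is capped (**5**), the silyl groups are exchanged for benzyl in one operation (**6**).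

**10 from 9 and 8.** Two C–Br bonds and two O–benzyl bonds are cut, back to catechol **8**. Each ether oxygen directs bromine para, so the 4,5-dibromide is the expected product.

## Roads not taken

**Alternative 1:** The cut is the C4–C4a bond of the flavanone, with the C2–O1 ether already in place. In the forward key step the (3R)-3-aryloxy-3-arylpropanoic acid A2 is activated with trifluoroacetic anhydride and its acyl carbon attacks ring A ortho to the ether oxygen. This closes ring C to the protected flavanone A3 without touching C2. A2 would come from phenol **20** and the (3S)-hydroxy ester A1 by Mitsunobu inversion and ester cleavage.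
- Merits: the stereocentre comes from a routine asymmetric reduction and is transferred stereospecifically. No rhodium or tin is needed. The two ortho positions of ring A are equivalent, so the closure is regiochemically unambiguous. From **20** it takes three steps where the chosen plan takes four.
- Weak points: the carbinol of A1 is benzylic and para-oxygenated, so displacement can leak through an ion pair and erode the enantiomeric purity; the carbonate on the 4'-oxygen is there to damp this and adds a protecting-group type. Cleaving a β-aryloxy ester invites E1cB loss of the phenoxide. The closure puts a configured benzylic ether, and then the flavanone, through a strongly acidic acylating medium beside six benzyl ethers, where opening to the chalcone would racemise C2.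
- Comparison: this road is one step shorter after **20** and avoids late asymmetric catalysis on a large substrate, which is a real advantage. Against it the chosen plan creates C2 in the penultimate step under neutral conditions, exposes it only to hydrogenolysis, and gives either enantiomer by choice of ligand. Alternative 1 is also an endgame only: it still needs a biaryl phenol such as **20**, so it does not compete with the aryne coupling for the central bond.

**Alternative 2:** The cut is the C4a–C5 bond of the flavone, so ring A of the flavone is built from an open chain. In the forward key step the tetraketo ester A5 is folded on Mg(OMe)2 so that the methylene between its third and fourth carbonyls attacks the ester carbon. This gives the acylphloroglucinol diketone A6, which would then be dehydrated to the flavone. A5 would be grown from the biaryl acid A4 by polyanion acylation.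
- Merits: A6 carries the flavone 5,7-hydroxyls free, which saves two benzyl groups. It is already the diketone that closes to the flavone, so no ester formation or acyl migration is needed.
- Weak points: the pentacarbonyl chain can fold in several ways (aldol closure to resorcylates, pyrone formation), and the Claisen mode must be imposed by the metal template. A5 is a tautomer mixture that needs strongly basic polyanion chemistry to make. The free phloroglucinol of A6 beside benzyl ethers complicates later steps. The ring it builds can be bought as **16**. It also presupposes A4, so the biaryl problem is untouched.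
- Comparison: more steps and more risk for a ring that is commercial. It is better only in protecting-group economy on the flavone ring A, against which the chosen plan sets two robust steps (10 and 11) from **16**.

**Alternative 3:** The cut is the flavone C2–C3 bond, with the carboxyl carbon held as the lactone of a 6H-benzo[c]chromen-6-one. In the forward key step the dilithium salt of **17** attacks the lactone carbonyl of A7, the ring A phenoxide leaves, and acid work-up closes O1–C2 to the flavone A8.
- Merits: acylation and carbon–carbon bond formation happen in one step, where the chosen plan uses two (steps 10 and 11). The lactone is a stable, easily purified acyl donor. The ester tether that makes it can also be used to form the hindered biaryl bond intramolecularly.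
- Weak points: opening the lactone frees an oxygen ortho to the axis, so ring A is no longer symmetric. That phenol must be benzylated again before the para allyl ether is removed, or the later chromanone closure could use the wrong oxygen and give the 8-linked isomer. The lactone carbonyl is crowded and the released phenoxide can re-add until the diketone enolate forms. Building A7 requires one ortho oxygen of ring A to be differentiated from the other at the outset.
- Comparison: for the flavone ring alone this road is as short or shorter, and its bond-forming step is arguably cleaner than an acyl migration at a hindered ester. Against it the chosen plan keeps ring A symmetric until O1 is used, which secures the 6-linkage without re-protection, and delivers the biaryl bond and the carboxyl carbon together in one ring-free operation.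

Key step: step 8

Assumption: the target specifies only C2, so the C6–C6' axis is treated as not configurationally defined and no atropisomer control is attempted.

## Route

Step 1
Reactants: 1 2-bromoresorcinol (2-bromobenzene-1,3-diol)
Product: 2 2-bromo-1,3-bis(tert-butyldimethylsilyloxy)benzene
Conditions: TBSCl (2.4 equiv), imidazole, DMF, 25 °C
Reagents that add atoms: tert-butyldimethylsilyl chloride, CC(C)(C)[Si](C)(C)Cl
Why: Silylation of phenols with a silyl chloride and imidazole; the silyl ethers have no aryl C–H bonds of their own, shield C4 and C6 in the next step and can later be exchanged for benzyl in one operation.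

Step 2
Reactants: 2 2-bromo-1,3-bis(tert-butyldimethylsilyloxy)benzene
Product: 4 4-bromo-3,5-bis(tert-butyldimethylsilyloxy)phenol, via arylboronic acid pinacol ester 3 (not isolated)
Conditions: [Ir(OMe)(cod)]2 (cat.), 4,4'-di-tert-butyl-2,2'-bipyridine, B2pin2, THF, 80 °C; then KHSO5 (as 2KHSO5·KHSO4·K2SO4), acetone/H2O, 0 → 25 °C
Reagents that add atoms: potassium peroxymonosulfate, [K+].[O-]S(=O)(=O)OO
Why: Iridium-catalysed C–H borylation is sterically governed and C5–H is the only ring C–H not ortho to a substituent; one-pot oxidation of the C–B bond of 3 (aryl shift from boron to oxygen) should give the phenol with the bromide untouched.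

Step 3
Reactants: 4 4-bromo-3,5-bis(tert-butyldimethylsilyloxy)phenol
Product: 5 2-bromo-1,3-bis(tert-butyldimethylsilyloxy)-5-(methoxymethoxy)benzene
Conditions: MOMCl, iPr2NEt, CH2Cl2, 0 → 25 °C
Reagents that add atoms: chloromethyl methyl ether, COCCl
Why: Alkylation of the single free phenol under amine base gives an acetal that survives fluoride, magnesium and amide base and is removed later by acid; this marks the oxygen that becomes O1 of the flavanone.

Step 4
Reactants: 5 2-bromo-1,3-bis(tert-butyldimethylsilyloxy)-5-(methoxymethoxy)benzene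
Product: 6 1,3-bis(benzyloxy)-2-bromo-5-(methoxymethoxy)benzene
Conditions: CsF (3 equiv), BnBr (2.5 equiv), DMF, 25 °C
Reagents that add atoms: benzyl bromide, BrCc1ccccc1
Why: Fluoride cleaves the two aryl silyl ethers and the caesium phenoxides are benzylated in situ (desilylative Williamson etherification); the acetal and the aryl bromide are inert.

Step 5
Reactants: 6 1,3-bis(benzyloxy)-2-bromo-5-(methoxymethoxy)benzene
Product: 7 [2,6-bis(benzyloxy)-4-(methoxymethoxy)phenyl]magnesium bromide (titrated THF solution)
Conditions: Mg turnings (I2-activated), THF, 45 °C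
Reagents that add atoms: magnesium, [Mg]
Why: Oxidative insertion of magnesium into the aryl C–Br bond (Grignard formation); benzyl ethers and the acetal do not react with the arylmagnesium halide.

Step 6
Reactants: 8 catechol (benzene-1,2-diol)
Product: 9 1,2-bis(benzyloxy)benzene
Conditions: BnBr (2.2 equiv), K2CO3, DMF, 60 °C
Reagents that add atoms: benzyl bromide, BrCc1ccccc1
Why: Williamson etherification of both phenols.

Step 7
Reactants: 9 1,2-bis(benzyloxy)benzene
Product: 10 1,2-bis(benzyloxy)-4,5-dibromobenzene
Conditions: Br2 (2.1 equiv), NaOAc, AcOH/CH2Cl2, 0 → 25 °C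
Reagents that add atoms: bromine, BrBr
Why: Electrophilic aromatic bromination; each ether oxygen directs para, so the two bromines enter C4 and C5 of the catechol ring, which is far more activated than the benzyl phenyl rings, and acetate buffers the HBr.

Step 8
Reactants: 7 [2,6-bis(benzyloxy)-4-(methoxymethoxy)phenyl]magnesium bromide; 10 1,2-bis(benzyloxy)-4,5-dibromobenzene; 11 carbon dioxide
Product: 15 4,5-bis(benzyloxy)-2-[2,6-bis(benzyloxy)-4-(methoxymethoxy)phenyl]benzoic acid, via 2-bromoarylmagnesium bromide 12 (not isolated), via 4,5-bis(benzyloxy)benzyne 13 (not isolated), via 2-biarylmagnesium bromide 14 (not isolated)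
Conditions: 7 (1.5 equiv), Mg turnings (1.3 equiv), THF, 60 °C, slow addition of 10; then CO2 (gas), −20 → 25 °C; 1 M HCl, 0 °C
Reagents that add atoms: none
Why: Magnesium inserts into one C–Br bond of 10 to give 12, which loses MgBr2 at 60 °C to form the symmetric aryne 13; the aryl carbon of 7 adds to one end of the strained triple bond (carbomagnesiation), forming the C6–C6' biaryl bond and leaving the new C–Mg bond of 14 on the neighbouring carbon, which CO2 then carboxylates to give acid 15 after acidification, with the future flavone C2 in place. The closest known reaction type is the addition of hindered aryl Grignard reagents to arynes generated in situ from 1,2-dihaloarenes and magnesium with electrophilic capture of the 2-biarylmagnesium halide, the usual one-pot entry to 2-functionalised 2',6'-dialkoxybiaryls. No ring is closed and no stereocentre is formed. The selectivity required is chemoselectivity: 7 must add to 13 before 14 adds to a second aryne or exchanges bromine for magnesium with 10; this is secured by slow addition of 10 into an excess of 7, which keeps the aryne concentration low, and by the crowding and internal O→Mg coordination of 14 by its ortho benzyloxy groups. Regiochemistry does not arise, because 13 has a mirror plane through the triple bond and 7 reacts only at its metallated carbon. The tri-ortho-substituted axis is formed by a strain-driven addition that is far less sensitive to crowding than a cross-coupling, and benzyl and methoxymethyl ethers are inert to aryl Grignard reagents under these conditions.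

Step 9
Reactants: 16 1-(2,4,6-trihydroxyphenyl)ethanone
Product: 17 1-[2,4-bis(benzyloxy)-6-hydroxyphenyl]ethanone
Conditions: BnBr (2.1 equiv), K2CO3, acetone, reflux
Reagents that add atoms: benzyl bromide, BrCc1ccccc1
Why: Williamson etherification; the hydroxyl hydrogen-bonded to the acetyl carbonyl is the least nucleophilic, so two equivalents of benzyl bromide should alkylate the 4-hydroxyl and one ortho hydroxyl and leave the chelated phenol free.

Step 10
Reactants: 15 4,5-bis(benzyloxy)-2-[2,6-bis(benzyloxy)-4-(methoxymethoxy)phenyl]benzoic acid; 17 1-[2,4-bis(benzyloxy)-6-hydroxyphenyl]ethanone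
Product: 18 2-acetyl-3,5-bis(benzyloxy)phenyl 4,5-bis(benzyloxy)-2-[2,6-bis(benzyloxy)-4-(methoxymethoxy)phenyl]benzoate
Conditions: DCC, DMAP (cat.), CH2Cl2, 0 → 25 °C
Reagents that add atoms: none
Why: Steglich esterification: the carbodiimide activates the acid and the acylpyridinium formed with DMAP acylates the only free phenol of 17; the neutral conditions keep the acetal and avoid an acid chloride that could lactonise onto an ortho benzyloxy group.

Step 11
Reactants: 18 2-acetyl-3,5-bis(benzyloxy)phenyl 4,5-bis(benzyloxy)-2-[2,6-bis(benzyloxy)-4-(methoxymethoxy)phenyl]benzoate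
Product: 20 5,7-bis(benzyloxy)-2-{4,5-bis(benzyloxy)-2-[2,6-bis(benzyloxy)-4-hydroxyphenyl]phenyl}-4H-chromen-4-one, via 1,3-diketone 19 (not isolated)
Conditions: LiN(SiMe3)2 (3 equiv), THF, −78 → 25 °C; then conc. HCl, MeOH, 60 °C
Reagents that add atoms: none
Why: Baker–Venkataraman rearrangement: the ketone enolate of 18 attacks the neighbouring aryl ester intramolecularly to give diketone 19; acid then closes the phenol onto the distal carbonyl and dehydrates to the flavone. The same methanolic acid cleaves the methoxymethyl acetal, with the excess methanol trapping the methoxymethyl cation as dimethoxymethane.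

Step 12
Reactants: 20 5,7-bis(benzyloxy)-2-{4,5-bis(benzyloxy)-2-[2,6-bis(benzyloxy)-4-hydroxyphenyl]phenyl}-4H-chromen-4-one
Product: 21 5,7-bis(benzyloxy)-2-{4,5-bis(benzyloxy)-2-[2,6-bis(benzyloxy)-4-hydroxy-3-iodophenyl]phenyl}-4H-chromen-4-one
Conditions: NIS (1.05 equiv), DMF, 0 °C
Reagents that add atoms: N-iodosuccinimide, O=C1CCC(=O)N1I
Why: Electrophilic aromatic iodination ortho to the free phenol; the para position is the biaryl carbon, the two ortho positions are equivalent, and the phenol ring is far more reactive than the fully etherified flavone rings, so one equivalent should give the mono-iodide.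

Step 13
Reactants: 21 5,7-bis(benzyloxy)-2-{4,5-bis(benzyloxy)-2-[2,6-bis(benzyloxy)-4-hydroxy-3-iodophenyl]phenyl}-4H-chromen-4-one
Product: 23 2-{2-[3-acetyl-2,6-bis(benzyloxy)-4-hydroxyphenyl]-4,5-bis(benzyloxy)phenyl}-5,7-bis(benzyloxy)-4H-chromen-4-one, via 1-ethoxyvinyl arene 22 (not isolated)
Conditions: Pd(PPh3)4 (cat.), tributyl(1-ethoxyvinyl)stannane, 1,4-dioxane, 100 °C; then 1 M HCl, THF, 25 °C
Reagents that add atoms: tributyl(1-ethoxyvinyl)stannane, CCCC[Sn](CCCC)(CCCC)C(=C)OCC; water, O
Why: Stille coupling with a 1-ethoxyvinylstannane as acetyl anion equivalent tolerates the free phenol, the benzyl ethers and the flavone; dilute acid hydrolyses enol ether 22 to the methyl ketone, which avoids the Lewis acids of a Friedel–Crafts or Fries acetylation.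

Step 14
Reactants: 23 2-{2-[3-acetyl-2,6-bis(benzyloxy)-4-hydroxyphenyl]-4,5-bis(benzyloxy)phenyl}-5,7-bis(benzyloxy)-4H-chromen-4-one
Product: 25 5,7-bis(benzyloxy)-6-{4,5-bis(benzyloxy)-2-[5,7-bis(benzyloxy)-4-oxo-4H-chromen-2-yl]phenyl}-4H-chromen-4-one, via enaminone 24 (not isolated)
Conditions: Me2NCH(OMe)2, toluene, 100 °C; then conc. HCl, CH2Cl2, 40 °C
Reagents that add atoms: N,N-dimethylformamide dimethyl acetal, COC(OC)N(C)C
Why: Condensation of the methyl ketone with the amide acetal gives enaminone 24; acid-promoted addition of the phenol to the enaminone β-carbon (6-endo closure) and loss of dimethylamine gives the 2,3-unsubstituted chromone, the standard chromone synthesis from 2-hydroxyacetophenones.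

Step 15
Reactants: 25 5,7-bis(benzyloxy)-6-{4,5-bis(benzyloxy)-2-[5,7-bis(benzyloxy)-4-oxo-4H-chromen-2-yl]phenyl}-4H-chromen-4-one; 26 4-(benzyloxy)phenylboronic acid
Product: 27 (2R)-5,7-bis(benzyloxy)-2-[4-(benzyloxy)phenyl]-6-{4,5-bis(benzyloxy)-2-[5,7-bis(benzyloxy)-4-oxo-4H-chromen-2-yl]phenyl}-2,3-dihydro-4H-chromen-4-one
Conditions: [Rh(OH)(cod)]2 (cat.), (R)-2,2'-bis[bis(3,4,5-trifluorophenyl)phosphino]-6,6'-dimethoxy-1,1'-biphenyl, 26 (3 equiv), CH2Cl2/H2O, 25 °C
Reagents that add atoms: none
Why: Hayashi–Miyaura reaction: the arylrhodium formed from 26 adds to the unsubstituted C2 of the chromone and water protonates the rhodium enolate; the new stereocentre C2 is set by the chiral bisphosphine (catalyst control), the (R)-ligand being the one the quadrant model for cyclic enones assigns to the 2R product, with the sense to be checked by circular dichroism of 27 and the (S)-ligand held in reserve. The flavone, whose C2 is fully substituted, is not a competent acceptor, and the base-free medium avoids retro-oxa-Michael opening.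

Step 16
Reactants: 27 (2R)-5,7-bis(benzyloxy)-2-[4-(benzyloxy)phenyl]-6-{4,5-bis(benzyloxy)-2-[5,7-bis(benzyloxy)-4-oxo-4H-chromen-2-yl]phenyl}-2,3-dihydro-4H-chromen-4-one
Product: 28 (2R)-6-[2-(5,7-dihydroxy-4-oxo-4H-chromen-2-yl)-4,5-dihydroxyphenyl]-5,7-dihydroxy-2-(4-hydroxyphenyl)-2,3-dihydro-4H-chromen-4-one (CNP0168406.2)
Conditions: H2 (1 atm), Pd/C (10 %), THF/MeOH, 25 °C
Reagents that add atoms: none
Why: Hydrogenolysis of the seven aryl benzyl ethers on palladium under neutral conditions; stopping at the required hydrogen uptake should leave the flavone C2=C3 bond, both carbonyls and the cyclic benzylic C2–O1 bond intact. The absence of acid and base protects C2 and the 6-linkage from retro-oxa-Michael equilibration.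

## Compound list

1 | 2-bromoresorcinol | Oc1cccc(O)c1Br | starting material
2 | 2-bromo-1,3-bis(tert-butyldimethylsilyloxy)benzene | CC(C)(C)[Si](C)(C)Oc1cccc(O[Si](C)(C)C(C)(C)C)c1Br | intermediate
3 | 2-[4-bromo-3,5-bis(tert-butyldimethylsilyloxy)phenyl]-4,4,5,5-tetramethyl-1,3,2-dioxaborolane | CC(C)(C)[Si](C)(C)Oc1cc(B2OC(C)(C)C(C)(C)O2)cc(O[Si](C)(C)C(C)(C)C)c1Br | intermediate
4 | 4-bromo-3,5-bis(tert-butyldimethylsilyloxy)phenol | CC(C)(C)[Si](C)(C)Oc1cc(O)cc(O[Si](C)(C)C(C)(C)C)c1Br | intermediate
5 | 2-bromo-1,3-bis(tert-butyldimethylsilyloxy)-5-(methoxymethoxy)benzene | COCOc1cc(O[Si](C)(C)C(C)(C)C)c(Br)c(O[Si](C)(C)C(C)(C)C)c1 | intermediate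
6 | 1,3-bis(benzyloxy)-2-bromo-5-(methoxymethoxy)benzene | COCOc1cc(OCc2ccccc2)c(Br)c(OCc2ccccc2)c1 | intermediate
7 | [2,6-bis(benzyloxy)-4-(methoxymethoxy)phenyl]magnesium bromide | Br[Mg]c1c(OCc2ccccc2)cc(OCOC)cc1OCc1ccccc1 | intermediate
8 | catechol | Oc1ccccc1O | starting material
9 | 1,2-bis(benzyloxy)benzene | c1ccc(COc2ccccc2OCc2ccccc2)cc1 | intermediate
10 | 1,2-bis(benzyloxy)-4,5-dibromobenzene | Brc1cc(OCc2ccccc2)c(OCc2ccccc2)cc1Br | intermediate
11 | carbon dioxide | O=C=O | starting material
12 | [4,5-bis(benzyloxy)-2-bromophenyl]magnesium bromide | Br[Mg]c1cc(OCc2ccccc2)c(OCc2ccccc2)cc1Br | intermediate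
13 | 4,5-bis(benzyloxy)benzyne (1,2-bis(benzyloxy)-4,5-didehydrobenzene) | C1#CC=C(OCc2ccccc2)C(OCc2ccccc2)=C1 | intermediate
14 | {4,5-bis(benzyloxy)-2-[2,6-bis(benzyloxy)-4-(methoxymethoxy)phenyl]phenyl}magnesium bromide | Br[Mg]c1cc(OCc2ccccc2)c(OCc2ccccc2)cc1-c1c(OCc2ccccc2)cc(OCOC)cc1OCc1ccccc1 | intermediate
15 | 4,5-bis(benzyloxy)-2-[2,6-bis(benzyloxy)-4-(methoxymethoxy)phenyl]benzoic acid | OC(=O)c1cc(OCc2ccccc2)c(OCc2ccccc2)cc1-c1c(OCc2ccccc2)cc(OCOC)cc1OCc1ccccc1 | intermediate
16 | 1-(2,4,6-trihydroxyphenyl)ethanone | CC(=O)c1c(O)cc(O)cc1O | starting material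
17 | 1-[2,4-bis(benzyloxy)-6-hydroxyphenyl]ethanone | CC(=O)c1c(O)cc(OCc2ccccc2)cc1OCc1ccccc1 | intermediate
18 | 2-acetyl-3,5-bis(benzyloxy)phenyl 4,5-bis(benzyloxy)-2-[2,6-bis(benzyloxy)-4-(methoxymethoxy)phenyl]benzoate | CC(=O)c1c(OC(=O)c2cc(OCc3ccccc3)c(OCc3ccccc3)cc2-c2c(OCc3ccccc3)cc(OCOC)cc2OCc2ccccc2)cc(OCc2ccccc2)cc1OCc1ccccc1 | intermediate
19 | 1-[2,4-bis(benzyloxy)-6-hydroxyphenyl]-3-{4,5-bis(benzyloxy)-2-[2,6-bis(benzyloxy)-4-(methoxymethoxy)phenyl]phenyl}propane-1,3-dione | O=C(CC(=O)c1cc(OCc2ccccc2)c(OCc2ccccc2)cc1-c1c(OCc2ccccc2)cc(OCOC)cc1OCc1ccccc1)c1c(O)cc(OCc2ccccc2)cc1OCc1ccccc1 | intermediate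
20 | 5,7-bis(benzyloxy)-2-{4,5-bis(benzyloxy)-2-[2,6-bis(benzyloxy)-4-hydroxyphenyl]phenyl}-4H-chromen-4-one | O=c1cc(-c2cc(OCc3ccccc3)c(OCc3ccccc3)cc2-c2c(OCc3ccccc3)cc(O)cc2OCc2ccccc2)oc2cc(OCc3ccccc3)cc(OCc3ccccc3)c12 | intermediate
21 | 5,7-bis(benzyloxy)-2-{4,5-bis(benzyloxy)-2-[2,6-bis(benzyloxy)-4-hydroxy-3-iodophenyl]phenyl}-4H-chromen-4-one | O=c1cc(-c2cc(OCc3ccccc3)c(OCc3ccccc3)cc2-c2c(OCc3ccccc3)cc(O)c(I)c2OCc2ccccc2)oc2cc(OCc3ccccc3)cc(OCc3ccccc3)c12 | intermediate
22 | 5,7-bis(benzyloxy)-2-{4,5-bis(benzyloxy)-2-[2,6-bis(benzyloxy)-3-(1-ethoxyvinyl)-4-hydroxyphenyl]phenyl}-4H-chromen-4-one | C=C(OCC)c1c(O)cc(OCc2ccccc2)c(-c2cc(OCc3ccccc3)c(OCc3ccccc3)cc2-c2cc(=O)c3c(OCc4ccccc4)cc(OCc4ccccc4)cc3o2)c1OCc1ccccc1 | intermediate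
23 | 2-{2-[3-acetyl-2,6-bis(benzyloxy)-4-hydroxyphenyl]-4,5-bis(benzyloxy)phenyl}-5,7-bis(benzyloxy)-4H-chromen-4-one | CC(=O)c1c(O)cc(OCc2ccccc2)c(-c2cc(OCc3ccccc3)c(OCc3ccccc3)cc2-c2cc(=O)c3c(OCc4ccccc4)cc(OCc4ccccc4)cc3o2)c1OCc1ccccc1 | intermediate
24 | 5,7-bis(benzyloxy)-2-(4,5-bis(benzyloxy)-2-{2,6-bis(benzyloxy)-3-[(2E)-3-(dimethylamino)prop-2-enoyl]-4-hydroxyphenyl}phenyl)-4H-chromen-4-one | CN(C)/C=C/C(=O)c1c(O)cc(OCc2ccccc2)c(-c2cc(OCc3ccccc3)c(OCc3ccccc3)cc2-c2cc(=O)c3c(OCc4ccccc4)cc(OCc4ccccc4)cc3o2)c1OCc1ccccc1 | intermediate
25 | 5,7-bis(benzyloxy)-6-{4,5-bis(benzyloxy)-2-[5,7-bis(benzyloxy)-4-oxo-4H-chromen-2-yl]phenyl}-4H-chromen-4-one | O=c1ccoc2cc(OCc3ccccc3)c(-c3cc(OCc4ccccc4)c(OCc4ccccc4)cc3-c3cc(=O)c4c(OCc5ccccc5)cc(OCc5ccccc5)cc4o3)c(OCc3ccccc3)c12 | intermediate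
26 | 4-(benzyloxy)phenylboronic acid | OB(O)c1ccc(OCc2ccccc2)cc1 | starting material
27 | (2R)-5,7-bis(benzyloxy)-2-[4-(benzyloxy)phenyl]-6-{4,5-bis(benzyloxy)-2-[5,7-bis(benzyloxy)-4-oxo-4H-chromen-2-yl]phenyl}-2,3-dihydro-4H-chromen-4-one | O=C1C[C@H](c2ccc(OCc3ccccc3)cc2)Oc2cc(OCc3ccccc3)c(-c3cc(OCc4ccccc4)c(OCc4ccccc4)cc3-c3cc(=O)c4c(OCc5ccccc5)cc(OCc5ccccc5)cc4o3)c(OCc3ccccc3)c21 | intermediate
28 | (2R)-6-[2-(5,7-dihydroxy-4-oxo-4H-chromen-2-yl)-4,5-dihydroxyphenyl]-5,7-dihydroxy-2-(4-hydroxyphenyl)-2,3-dihydro-4H-chromen-4-one | O=C1C[C@H](c2ccc(O)cc2)Oc2cc(O)c(-c3cc(O)c(O)cc3-c3cc(=O)c4c(O)cc(O)cc4o3)c(O)c21 | target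

## Step count and least certain steps

Total: 16 steps. Longest linear sequence: 13 steps (steps 1–5, 8, 10–16). Steps 6–7 and step 9 are side branches.

**Step 8 (key step).** The most likely failure is loss of chemoselectivity: the less hindered 14 adds to a second aryne (oligoarylation), or 14 exchanges with 10 so that a 2-bromobiaryl forms instead of the acid. Slow addition by the di-ortho-substituted 7 makes both more likely. The fallback is a Negishi coupling that forms the same axis with the carboxyl carbon already present. It sets out from 10 and 7. Bromine–magnesium exchange on 10 with iPrMgBr at −15 °C gives 12 below its elimination temperature, and trapping with methyl chloroformate gives methyl 4,5-bis(benzyloxy)-2-bromobenzoate F1. Reagent 7 is transmetalated with ZnCl2 to [2,6-bis(benzyloxy)-4-(methoxymethoxy)phenyl]zinc chloride F2. Coupling of F1 and F2 with Pd2(dba)3 and 2-dicyclohexylphosphino-2',6'-dimethoxybiphenyl in THF at 60 °C should give methyl 4,5-bis(benzyloxy)-2-[2,6-bis(benzyloxy)-4-(methoxymethoxy)phenyl]benzoate F3. Saponification with LiOH returns to the route at 15.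

**Step 11.** The acid stage must dehydrate a crowded diketone at 60 °C. Under these conditions the peri 5-benzyl ether may be lost, and the methoxymethyl cation may be captured by the electron-rich phenol ring instead of by methanol. Sluggish acyl transfer at the hindered benzoate is the second concern. The fallback closes the flavone oxidatively and separates ring closure from acetal cleavage. It sets out from 15. Reduction with LiAlH4 gives {4,5-bis(benzyloxy)-2-[2,6-bis(benzyloxy)-4-(methoxymethoxy)phenyl]phenyl}methanol F4, and MnO2 gives the aldehyde 4,5-bis(benzyloxy)-2-[2,6-bis(benzyloxy)-4-(methoxymethoxy)phenyl]benzaldehyde F5. Claisen–Schmidt condensation with 17 (KOH, EtOH/THF) gives the 2'-hydroxychalcone (2E)-1-[2,4-bis(benzyloxy)-6-hydroxyphenyl]-3-{4,5-bis(benzyloxy)-2-[2,6-bis(benzyloxy)-4-(methoxymethoxy)phenyl]phenyl}prop-2-en-1-one F6. Catalytic I2 in DMSO at 120 °C cyclises and dehydrogenates it to 5,7-bis(benzyloxy)-2-{4,5-bis(benzyloxy)-2-[2,6-bis(benzyloxy)-4-(methoxymethoxy)phenyl]phenyl}-4H-chromen-4-one F7. The acetal is then cleaved with HCl in MeOH at 25 °C, which returns to the route at 20.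

**Step 13.** The iodide is flanked by a hydroxyl and a benzyloxy group, so slow oxidative addition or transmetalation and competing protodeiodination are the likely problems. The fallback is a Fries route that bypasses steps 12 and 13. It sets out from 20. Acetylation (Ac2O, pyridine) gives 4-{4,5-bis(benzyloxy)-2-[5,7-bis(benzyloxy)-4-oxo-4H-chromen-2-yl]phenyl}-3,5-bis(benzyloxy)phenyl acetate F8. Fries rearrangement with catalytic Sc(OTf)3 in toluene can only migrate the acetyl group to one of the two equivalent ortho positions, returning to the route at 23. It is held in reserve because of the Lewis acid exposure of the benzyl ethers.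

**Step 15.** The chromone is electron-rich and crowded at C6, so low conversion is possible; poor facial selectivity, or an unexpected sense of induction, is the other risk. The fallback goes through the chalcone and bypasses steps 14 and 15. It sets out from 23. Claisen–Schmidt condensation with 4-(benzyloxy)benzaldehyde F9 (KOH, EtOH/THF) gives the 2'-hydroxychalcone 2-(2-{2,6-bis(benzyloxy)-3-[(2E)-3-(4-benzyloxyphenyl)prop-2-enoyl]-4-hydroxyphenyl}-4,5-bis(benzyloxy)phenyl)-5,7-bis(benzyloxy)-4H-chromen-4-one F10. Oxa-Michael closure with NaOAc in refluxing EtOH gives the racemic flavanone rac-27 F11. Preparative chromatography on a chiral stationary phase returns the 2R enantiomer to the route at 27, at the cost of half the material.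

**Step 16.** Over-reduction is the risk: hydrogenolysis of the benzylic C2–O1 bond to a dihydrochalcone or saturation of the flavone C2=C3 bond, set against incomplete cleavage of the hindered ethers next to the axis. The fallback is non-reductive. It sets out from 27: BCl3 with pentamethylbenzene as cation scavenger in CH2Cl2 at −78 °C should remove all seven benzyl groups and arrive directly at 28; no new compound is formed (F0).

## Further compounds

F1 | step 8 | methyl 4,5-bis(benzyloxy)-2-bromobenzoate | COC(=O)c1cc(OCc2ccccc2)c(OCc2ccccc2)cc1Br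
F2 | step 8 | [2,6-bis(benzyloxy)-4-(methoxymethoxy)phenyl]zinc chloride | Cl[Zn]c1c(OCc2ccccc2)cc(OCOC)cc1OCc1ccccc1
F3 | step 8 | methyl 4,5-bis(benzyloxy)-2-[2,6-bis(benzyloxy)-4-(methoxymethoxy)phenyl]benzoate | COC(=O)c1cc(OCc2ccccc2)c(OCc2ccccc2)cc1-c1c(OCc2ccccc2)cc(OCOC)cc1OCc1ccccc1
F4 | step 11 | {4,5-bis(benzyloxy)-2-[2,6-bis(benzyloxy)-4-(methoxymethoxy)phenyl]phenyl}methanol | OCc1cc(OCc2ccccc2)c(OCc2ccccc2)cc1-c1c(OCc2ccccc2)cc(OCOC)cc1OCc1ccccc1
F5 | step 11 | 4,5-bis(benzyloxy)-2-[2,6-bis(benzyloxy)-4-(methoxymethoxy)phenyl]benzaldehyde | O=Cc1cc(OCc2ccccc2)c(OCc2ccccc2)cc1-c1c(OCc2ccccc2)cc(OCOC)cc1OCc1ccccc1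
F6 | step 11 | (2E)-1-[2,4-bis(benzyloxy)-6-hydroxyphenyl]-3-{4,5-bis(benzyloxy)-2-[2,6-bis(benzyloxy)-4-(methoxymethoxy)phenyl]phenyl}prop-2-en-1-one | O=C(/C=C/c1cc(OCc2ccccc2)c(OCc2ccccc2)cc1-c1c(OCc2ccccc2)cc(OCOC)cc1OCc1ccccc1)c1c(O)cc(OCc2ccccc2)cc1OCc1ccccc1
F7 | step 11 | 5,7-bis(benzyloxy)-2-{4,5-bis(benzyloxy)-2-[2,6-bis(benzyloxy)-4-(methoxymethoxy)phenyl]phenyl}-4H-chromen-4-one | O=c1cc(-c2cc(OCc3ccccc3)c(OCc3ccccc3)cc2-c2c(OCc3ccccc3)cc(OCOC)cc2OCc2ccccc2)oc2cc(OCc3ccccc3)cc(OCc3ccccc3)c12
F8 | step 13 | 4-{4,5-bis(benzyloxy)-2-[5,7-bis(benzyloxy)-4-oxo-4H-chromen-2-yl]phenyl}-3,5-bis(benzyloxy)phenyl acetate | CC(=O)Oc1cc(OCc2ccccc2)c(-c2cc(OCc3ccccc3)c(OCc3ccccc3)cc2-c2cc(=O)c3c(OCc4ccccc4)cc(OCc4ccccc4)cc3o2)c(OCc2ccccc2)c1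
F9 | step 15 | 4-(benzyloxy)benzaldehyde | O=Cc1ccc(OCc2ccccc2)cc1
F10 | step 15 | 2-(2-{2,6-bis(benzyloxy)-3-[(2E)-3-(4-benzyloxyphenyl)prop-2-enoyl]-4-hydroxyphenyl}-4,5-bis(benzyloxy)phenyl)-5,7-bis(benzyloxy)-4H-chromen-4-one | O=C(/C=C/c1ccc(OCc2ccccc2)cc1)c1c(O)cc(OCc2ccccc2)c(-c2cc(OCc3ccccc3)c(OCc3ccccc3)cc2-c2cc(=O)c3c(OCc4ccccc4)cc(OCc4ccccc4)cc3o2)c1OCc1ccccc1
F11 | step 15 | rac-5,7-bis(benzyloxy)-2-[4-(benzyloxy)phenyl]-6-{4,5-bis(benzyloxy)-2-[5,7-bis(benzyloxy)-4-oxo-4H-chromen-2-yl]phenyl}-2,3-dihydro-4H-chromen-4-one (rac-27) | O=C1CC(c2ccc(OCc3ccccc3)cc2)Oc2cc(OCc3ccccc3)c(-c3cc(OCc4ccccc4)c(OCc4ccccc4)cc3-c3cc(=O)c4c(OCc5ccccc5)cc(OCc5ccccc5)cc4o3)c(OCc3ccccc3)c21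
F0 | step 16 | none | none
A1 | alternative 1 | methyl (3S)-3-{4-[(benzyloxycarbonyl)oxy]phenyl}-3-hydroxypropanoate | COC(=O)C[C@H](O)c1ccc(OC(=O)OCc2ccccc2)cc1
A2 | alternative 1 | (3R)-3-{4-[(benzyloxycarbonyl)oxy]phenyl}-3-(4-{4,5-bis(benzyloxy)-2-[5,7-bis(benzyloxy)-4-oxo-4H-chromen-2-yl]phenyl}-3,5-bis(benzyloxy)phenoxy)propanoic acid | OC(=O)C[C@H](c1ccc(OC(=O)OCc2ccccc2)cc1)Oc1cc(OCc2ccccc2)c(-c2cc(OCc3ccccc3)c(OCc3ccccc3)cc2-c2cc(=O)c3c(OCc4ccccc4)cc(OCc4ccccc4)cc3o2)c(OCc2ccccc2)c1
A3 | alternative 1 | (2R)-hexabenzyl ether 4'-benzyl carbonate of the target | O=C1C[C@H](c2ccc(OC(=O)OCc3ccccc3)cc2)Oc2cc(OCc3ccccc3)c(-c3cc(OCc4ccccc4)c(OCc4ccccc4)cc3-c3cc(=O)c4c(OCc5ccccc5)cc(OCc5ccccc5)cc4o3)c(OCc3ccccc3)c21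
A4 | alternative 2 | 2-[4-(allyloxy)-2,6-bis(benzyloxy)phenyl]-4,5-bis(benzyloxy)benzoic acid | OC(=O)c1cc(OCc2ccccc2)c(OCc2ccccc2)cc1-c1c(OCc2ccccc2)cc(OCC=C)cc1OCc1ccccc1
A5 | alternative 2 | methyl 9-{2-[4-(allyloxy)-2,6-bis(benzyloxy)phenyl]-4,5-bis(benzyloxy)phenyl}-3,5,7,9-tetraoxononanoate | COC(=O)CC(=O)CC(=O)CC(=O)CC(=O)c1cc(OCc2ccccc2)c(OCc2ccccc2)cc1-c1c(OCc2ccccc2)cc(OCC=C)cc1OCc1ccccc1
A6 | alternative 2 | 1-{2-[4-(allyloxy)-2,6-bis(benzyloxy)phenyl]-4,5-bis(benzyloxy)phenyl}-3-(2,4,6-trihydroxyphenyl)propane-1,3-dione | O=C(CC(=O)c1c(O)cc(O)cc1O)c1cc(OCc2ccccc2)c(OCc2ccccc2)cc1-c1c(OCc2ccccc2)cc(OCC=C)cc1OCc1ccccc1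
A7 | alternative 3 | 3-(allyloxy)-1,8,9-tris(benzyloxy)-6H-benzo[c]chromen-6-one | O=C1Oc2cc(OCC=C)cc(OCc3ccccc3)c2-c2cc(OCc3ccccc3)c(OCc3ccccc3)cc21
A8 | alternative 3 | 2-{2-[4-(allyloxy)-2-(benzyloxy)-6-hydroxyphenyl]-4,5-bis(benzyloxy)phenyl}-5,7-bis(benzyloxy)-4H-chromen-4-one | O=c1cc(-c2cc(OCc3ccccc3)c(OCc3ccccc3)cc2-c2c(O)cc(OCC=C)cc2OCc2ccccc2)oc2cc(OCc3ccccc3)cc(OCc3ccccc3)c12
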